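## Numbering used throughout

1 2,4,6-trihydroxybenzaldehyde · 2 prenyl bromide · 3 4-O-prenyl aldehyde · 4 mono-MOM salicylaldehyde (ring A fragment) · 5 homovanillic acid · 6 its methyl ester · 7 MOM ether of 6 · 8 silyl ketene acetal of 7 (not isolated) · 9 α-bromo ester (ring B fragment) · 10 aryloxy ester aldehyde · 11 diol · 12 dialdehyde (precursor of the key step) · 13 bis-MOM dihydroflavonol (product of the key step) · 14 target.

## Analysis of the target

Compound 14 is a 2,3-trans-dihydroflavonol. A chroman-4-one (ring C) is fused to a phloroglucinol-type ring A that carries a free, carbonyl-chelated hydroxyl at C5 and a 3-methylbut-2-enyl (prenyl) ether at O7. A 4-hydroxy-3-methoxyphenyl ring B sits at C2. The only stereocentres are C2 (R, benzylic, bound to O1) and C3 (R, the carbinol next to the C4 ketone); they are adjacent and trans, so ring B and the 3-hydroxyl are both equatorial, which is also the more stable arrangement. The prenyl ether excludes hydrogenolysis, ozonolysis, peracids and strong acids. The β-aryloxy ketone opens by elimination of O1 under strong base, C3 is enolisable, and a free 4'-hydroxyl lets the C2–O1 bond ionise through a quinone methide. The difficulty is to set two contiguous stereocentres beside a ketone in a ring that tolerates neither strong base nor strong acid, and to tell apart the three oxygens of ring A (O1, O5, O7). The strategy rests on C3–C4 being the central bond of an acyloin: cutting it leaves the ring A aldehyde (C4) and an aliphatic aldehyde (C3). In that dialdehyde C2 lies between O1, ring B and the C3 formyl group, so its hydrogen is acidic and the centre can equilibrate while a chiral catalyst closes ring C.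

## Retrosynthetic reasoning

**14 ⇐ 13.** The last operation is only the loss of two acetal protecting groups; no skeletal bond is cut. In 13, O5 and O4' carry methoxymethyl groups and O7 already carries the prenyl group. Acetals survive base, hydride and carbene chemistry and ionise in dilute acid far more readily than an allylic aryl ether. Benzyl, allyl or p-methoxybenzyl groups would each need conditions that attack the prenyl unit. Both hydroxyls must stay masked up to this point: a free 5-hydroxyl would deactivate the ring A aldehyde as its phenoxide, and a free 4'-hydroxyl would let C2–O1 ionise.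

**13 ⇐ 12.** The C3–C4 bond is cut, which opens ring C and removes both stereocentres. A cut at O1–C2 or C4–C4a would need a precursor that already holds both centres. This cut leads to dialdehyde 12, whose only stereocentre is labile, so it can be made as a racemate. The forward reaction has to make the ring A aldehyde the acyl anion donor and the aliphatic aldehyde the acceptor, close a six-membered ring, and take one enantiomer of a racemising substrate through to product.

**12 ⇐ 11 ⇐ 10.** No carbon–carbon bond is cut here; the two formyl groups of 12 are traced to the two primary alcohols of 11, and these to the aldehyde and ester of 10. Dialdehyde 12 is too labile to carry through several steps, so it is made last and used at once. Treating both carbonyls of 10 alike, by reducing both and oxidising both, avoids masking the aromatic aldehyde as an acetal, which would cost two steps and put the ortho MOM group at risk under acid.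

**10 ⇐ 4 + 9.** The O1–C2 ether bond is cut. The oxygen belongs to ring A from the start, and the α-bromo ester 9 is a strongly activated electrophile, so the two halves of the molecule are joined in one convergent step. The forward reaction must alkylate a chelated phenol at oxygen without letting the new ester enolate add to the neighbouring aldehyde.

**4 ⇐ 3 ⇐ 1 + 2.** Two O–C bonds are cut. The three hydroxyls of 1 are told apart by acidity and hydrogen bonding: the para hydroxyl is alkylated first by 2, then one of the two equivalent ortho hydroxyls is capped. The remaining chelated hydroxyl becomes O1.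

**9 ⇐ 8 ⇐ 7 ⇐ 6 ⇐ 5.** The C–Br bond, the phenol protecting group and the ester are removed in turn. Ring B with its two-carbon side chain is bought as 5, so only the oxidation level at the benzylic carbon has to be adjusted.

## Alternatives that were turned down

**Alternative 1:** Ring A is built last by cutting C4a–C5. The precursor is the dihydropyranone A2, which holds ring C with both stereocentres and a 3-oxobutanoate chain at C8a. With Mg(OCH3)2 its extended enolate would attack the chain ester through C4a, and loss of methanol and enolisation would give the 5,7-dihydroxy compound A1.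
- For: the stereocentres would come from established aldol or dihydroxylation chemistry before the key step. Ring A would arrive with O5 chelated and O7 free, so the prenyl group could go on directly and the silyl groups would leave with fluoride. That end game is gentler on the prenyl ether than acid, and on this point the alternative is stronger.
- Against: A2 needs a long synthesis (pyranone construction and chain extension). During the basic aromatisation C3 is α to the vinylogous ester carbonyl and can enolise, and the ring can open by elimination of O1 at the benzylic C2. The active methylene of the chain can also attack the C4 ketone.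
- Comparison: the chosen route takes ring A from a cheap aldehyde and creates both stereocentres in the ring-closing step, so nothing stereochemical has to survive a strongly basic step, and it is clearly shorter.

**Alternative 2:** The C4–C4a bond is cut. Acid A4, activated with (CF3CO)2O as the mixed anhydride, would acylate the symmetric 3,5-dibenzyloxyphenoxy ring ortho to O1 and give A3.
- For: both positions ortho to O1 are equivalent and strongly activated, so there is no regiochemical question. The stereocentres derive from asymmetric dihydroxylation of a cinnamate, with the aryl ether introduced by inversion at the benzylic carbon. The ring closure is a well-known reaction type. On the reliability of the ring closure and of the stereocentres this alternative is stronger.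
- Against: the benzylic ether carries a p-alkoxyphenyl group and can ionise in the strongly acidic acylation medium. Installing it by substitution at an electron-rich benzylic carbon invites loss of stereochemical purity. The four benzyl groups can only be removed by hydrogenolysis, which must precede prenylation, so O7 would have to be alkylated selectively against O4' on the unprotected, base-sensitive dihydroflavonol.
- Comparison: the chosen route offers a ring A that is differentiated from its first step, no hydrogenolysis, no late base treatment of the free dihydroflavonol, and fewer steps.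

**Alternative 3:** O1–C8a and C4–C4a are both cut. CsF would release an aryne from the silylaryl triflate A6; the benzylic alkoxide of hydroxy ester A7 would add at C8a and the resulting aryl anion would attack the ester to give A5.
- For: two bonds form in one step, and the regiochemistry is inherent, since an alkoxide adds to a 3-alkoxyaryne distal to the flanking oxygen and so places the aryl anion at C4a. The stereocentres are fixed beforehand. On bonds formed per step it is stronger.
- Against: A7 must be the anti hydroxy ester, which is not the direct product of syn-dihydroxylation of the E-cinnamate, so an inversion or an anti-selective glycolate aldol is needed. A secondary benzylic alkoxide under fluoride can undergo retro-aldol cleavage, and the aryl anion can be quenched by proton transfer before it acylates. A6 needs several steps, and with two equal MOM groups on ring A the prenyl group could only go on after global deprotection.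
- Comparison: the key step is no less speculative than the chosen one, the route is longer, and the differentiation of O5 and O7 is lost.

Key step: step 9

Assumption: the sense of induction of the aminoindanol-derived triazolylidene on this substrate class cannot be taken from precedent. The salt in step 9 is used as the enantiomer that delivers the 2R,3R series; the first runs settle the choice.

## Route

Step 1
Reactants: 1 2,4,6-trihydroxybenzaldehyde; 2 prenyl bromide (1-bromo-3-methylbut-2-ene)
Product: 3 2,6-dihydroxy-4-(3-methylbut-2-enyloxy)benzaldehyde
Conditions: K2CO3 (1.0 equiv), acetone, 0 °C → rt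
Reagents that add atoms: none
Why: Williamson ether synthesis; with one equivalent of base the monoanion of 1 is the 4-phenoxide (para to the formyl group, most acidic, not chelated), and O-alkylation by the allylic bromide should outrun C-alkylation in a dipolar solvent while the ortho hydroxyls stay hydrogen-bonded or hindered.

Step 2
Reactants: 3 2,6-dihydroxy-4-(3-methylbut-2-enyloxy)benzaldehyde
Product: 4 2-hydroxy-6-(methoxymethoxy)-4-(3-methylbut-2-enyloxy)benzaldehyde
Conditions: MOMCl (1.1 equiv), i-Pr2NEt, CH2Cl2, 0 °C → rt
Reagents that add atoms: chloromethyl methyl ether, COCCl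
Why: Acetal (MOM) protection of a phenol; the two ortho hydroxyls of 3 are equivalent, and once one is capped the other is locked in a hydrogen bond to the aldehyde and resists a second alkylation under amine base.

Step 3
Reactants: 5 homovanillic acid
Product: 6 methyl (4-hydroxy-3-methoxyphenyl)acetate
Conditions: MeOH, H2SO4 (cat.), reflux
Reagents that add atoms: methanol, CO
Why: Fischer esterification; the phenol is inert under these conditions.

Step 4
Reactants: 6 methyl (4-hydroxy-3-methoxyphenyl)acetate
Product: 7 methyl [3-methoxy-4-(methoxymethoxy)phenyl]acetate
Conditions: MOMCl, i-Pr2NEt, CH2Cl2, 0 °C → rt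
Reagents that add atoms: chloromethyl methyl ether, COCCl
Why: MOM protection of the guaiacol hydroxyl under amine base, which leaves the ester and its acidic methylene untouched.

Step 5
Reactants: 7 methyl [3-methoxy-4-(methoxymethoxy)phenyl]acetate
Product: 9 methyl 2-bromo-2-[3-methoxy-4-(methoxymethoxy)phenyl]acetate (racemic), via trimethylsilyl ketene acetal 8 (not isolated)
Conditions: LiN(SiMe3)2, THF, –78 °C; Me3SiCl; then NBS, –78 → 0 °C
Reagents that add atoms: N-bromosuccinimide, O=C1CCC(=O)N1Br; chlorotrimethylsilane, C[Si](C)(C)Cl (its atoms stay only in 8)
Why: Ester enolate formation, O-silylation and electrophilic bromination of the ketene acetal; the ketene acetal is far more nucleophilic than the protected arene, so bromine should enter only at the benzylic α-carbon and double bromination is avoided.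

Step 6
Reactants: 4 2-hydroxy-6-(methoxymethoxy)-4-(3-methylbut-2-enyloxy)benzaldehyde; 9 methyl 2-bromo-2-[3-methoxy-4-(methoxymethoxy)phenyl]acetate
Product: 10 methyl 2-[2-formyl-3-(methoxymethoxy)-5-(3-methylbut-2-enyloxy)phenoxy]-2-[3-methoxy-4-(methoxymethoxy)phenyl]acetate (racemic)
Conditions: K2CO3, DMF, 0 °C → rt
Reagents that add atoms: none
Why: Williamson etherification (SN2) of the chelated phenoxide with an activated secondary benzylic α-bromo ester; room temperature keeps the ester enolate from adding to the neighbouring, poorly electrophilic trialkoxy aldehyde. The new centre forms as the racemate, which is what the key step needs.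

Step 7
Reactants: 10 methyl 2-[2-formyl-3-(methoxymethoxy)-5-(3-methylbut-2-enyloxy)phenoxy]-2-[3-methoxy-4-(methoxymethoxy)phenyl]acetate
Product: 11 2-[2-(hydroxymethyl)-3-(methoxymethoxy)-5-(3-methylbut-2-enyloxy)phenoxy]-2-[3-methoxy-4-(methoxymethoxy)phenyl]ethanol (racemic)
Conditions: LiAlH4, THF, 0 °C
Reagents that add atoms: none
Why: Hydride reduction of ester and aldehyde to the diol in one operation, which makes an acetal mask for the aryl aldehyde unnecessary; ethers, acetals and the trisubstituted alkene are inert to LiAlH4.

Step 8
Reactants: 11 2-[2-(hydroxymethyl)-3-(methoxymethoxy)-5-(3-methylbut-2-enyloxy)phenoxy]-2-[3-methoxy-4-(methoxymethoxy)phenyl]ethanol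
Product: 12 2-{1-[3-methoxy-4-(methoxymethoxy)phenyl]-2-oxoethoxy}-6-(methoxymethoxy)-4-(3-methylbut-2-enyloxy)benzaldehyde (racemate; the (1R) enantiomer is the one drawn)
Conditions: Dess–Martin periodinane (3 equiv), NaHCO3, CH2Cl2, 0 °C → rt; crude product used at once
Reagents that add atoms: none
Why: Dess–Martin oxidation of both primary alcohols under buffered, non-basic conditions; the electron-rich benzylic alcohol should go first, and the aldehyde it gives is too poor an electrophile to trap the remaining hydroxyl as a lactol. The labile α-aryloxy aldehyde is not chromatographed.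

Step 9
Reactants: 12 2-{1-[3-methoxy-4-(methoxymethoxy)phenyl]-2-oxoethoxy}-6-(methoxymethoxy)-4-(3-methylbut-2-enyloxy)benzaldehyde
Product: 13 (2R,3R)-3-hydroxy-5-(methoxymethoxy)-2-[3-methoxy-4-(methoxymethoxy)phenyl]-7-(3-methylbut-2-enyloxy)chroman-4-one
Conditions: enantiopure cis-2-(pentafluorophenyl)-5a,10b-dihydro-4H,6H-indeno[2,1-b][1,2,4]triazolo[4,3-d][1,4]oxazinium tetrafluoroborate (15 mol %, the enantiomer leading to (2R,3R)-13), i-Pr2NEt (1 equiv), toluene (0.02 M), 4 Å MS, 0 °C → rt, Ar
Reagents that add atoms: none
Why: Proposed new method: the carbene freed from the triazolium salt adds to the ring A aldehyde, proton transfer gives the Breslow intermediate with nucleophilic C4, this attacks the aliphatic formyl carbon C3, and proton transfer with loss of the carbene releases the acyloin. The closest known reaction type is the enantioselective intramolecular crossed aldehyde–ketone benzoin reaction under chiral triazolylidene catalysis, which gives 3-hydroxychroman-4-ones; an aldehyde acceptor and the dynamic resolution of its α-centre have not been shown. Ring C closes in a 6-exo-trig mode. C2 is controlled by the catalyst: its hydrogen in 12, flanked by the formyl group, ring B and O1, exchanges through the enol under the amine base, so the enantiomers interconvert and the chiral carbene should take the whole racemate through the faster diastereomeric transition state; once C3 is a carbinol, C2 is no longer acidic and stays fixed. C3 is controlled by the substrate: ring B sits pseudo-equatorial in the chair-like closure and directs the attack so that the new hydroxyl comes out trans, which is also the more stable diequatorial isomer. The step needs the aromatic aldehyde as donor and the aliphatic one as acceptor; the α-branched, α-oxygenated aliphatic aldehyde is the better electrophile and should form its own Breslow intermediate only slowly, and the conjugated ketone is the thermodynamically preferred acyloin, to which the regioisomer can revert by retro-benzoin. Low temperature, a weak amine base, a non-polar solvent and high dilution are chosen to hold back loss of the ring A aryloxide from a carbene adduct of the aliphatic aldehyde, aldol addition of the enol to the ring A aldehyde, and intermolecular coupling.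

Step 10
Reactants: 13 (2R,3R)-3-hydroxy-5-(methoxymethoxy)-2-[3-methoxy-4-(methoxymethoxy)phenyl]-7-(3-methylbut-2-enyloxy)chroman-4-one
Product: 14 (2R,3R)-3,5-dihydroxy-2-(4-hydroxy-3-methoxyphenyl)-7-(3-methylbut-2-enyloxy)chroman-4-one
Conditions: HCl (ca. 0.5 M), MeOH–THF, 25–35 °C, stopped when the 4'-acetal is gone
Reagents that add atoms: none
Why: Acid-catalysed transacetalisation of the two aryl MOM ethers to methanol; each acetal ionises through an oxocarbenium ion after protonation at its basic methoxy oxygen, far more easily than the prenyl ether, whose oxygen is a weakly basic vinylogous ester oxygen. The trans-acyloin is configurationally stable in dilute acid.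

## Compound list

1 | 2,4,6-trihydroxybenzaldehyde | O=Cc1c(O)cc(O)cc1O | starting material
2 | prenyl bromide (1-bromo-3-methylbut-2-ene) | CC(C)=CCBr | starting material
3 | 2,6-dihydroxy-4-(3-methylbut-2-enyloxy)benzaldehyde | O=Cc1c(O)cc(OCC=C(C)C)cc1O | intermediate
4 | 2-hydroxy-6-(methoxymethoxy)-4-(3-methylbut-2-enyloxy)benzaldehyde | COCOc1cc(OCC=C(C)C)cc(O)c1C=O | intermediate
5 | homovanillic acid | COc1cc(CC(=O)O)ccc1O | starting material
6 | methyl (4-hydroxy-3-methoxyphenyl)acetate | COC(=O)Cc1ccc(O)c(OC)c1 | intermediate
7 | methyl [3-methoxy-4-(methoxymethoxy)phenyl]acetate | COCOc1ccc(CC(=O)OC)cc1OC | intermediate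
8 | 1-methoxy-2-[3-methoxy-4-(methoxymethoxy)phenyl]-1-(trimethylsilyloxy)ethene (mixture of geometric isomers; not isolated) | COCOc1ccc(C=C(OC)O[Si](C)(C)C)cc1OC | intermediate
9 | methyl 2-bromo-2-[3-methoxy-4-(methoxymethoxy)phenyl]acetate (racemic) | COCOc1ccc(C(Br)C(=O)OC)cc1OC | intermediate
10 | methyl 2-[2-formyl-3-(methoxymethoxy)-5-(3-methylbut-2-enyloxy)phenoxy]-2-[3-methoxy-4-(methoxymethoxy)phenyl]acetate (racemic) | COCOc1ccc(C(Oc2cc(OCC=C(C)C)cc(OCOC)c2C=O)C(=O)OC)cc1OC | intermediate
11 | 2-[2-(hydroxymethyl)-3-(methoxymethoxy)-5-(3-methylbut-2-enyloxy)phenoxy]-2-[3-methoxy-4-(methoxymethoxy)phenyl]ethanol (racemic) | COCOc1ccc(C(CO)Oc2cc(OCC=C(C)C)cc(OCOC)c2CO)cc1OC | intermediate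
12 | 2-{(1R)-1-[3-methoxy-4-(methoxymethoxy)phenyl]-2-oxoethoxy}-6-(methoxymethoxy)-4-(3-methylbut-2-enyloxy)benzaldehyde (made and used as the racemate, the enantiomers interconvert in step 9; reacting enantiomer drawn) | COc1cc([C@H](C=O)Oc2cc(OCC=C(C)C)cc(OCOC)c2C=O)ccc1OCOC | intermediate
13 | (2R,3R)-3-hydroxy-5-(methoxymethoxy)-2-[3-methoxy-4-(methoxymethoxy)phenyl]-7-(3-methylbut-2-enyloxy)chroman-4-one | COc1cc([C@H]2Oc3cc(OCC=C(C)C)cc(OCOC)c3C(=O)[C@@H]2O)ccc1OCOC | intermediate
14 | (2R,3R)-3,5-dihydroxy-2-(4-hydroxy-3-methoxyphenyl)-7-(3-methylbut-2-enyloxy)chroman-4-one | COc1cc([C@H]2Oc3cc(OCC=C(C)C)cc(O)c3C(=O)[C@@H]2O)ccc1O | target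

## Step count and least certain steps

Total: 10 steps. Longest linear sequence: 8 steps (5 → 14 through steps 3 to 10).

**Step 9 (key step, proposed new method).**
- What may go wrong: acyl anion formation at the aliphatic aldehyde instead of the hindered, electron-rich, doubly ortho-substituted ring A aldehyde. This would be followed either by expulsion of the ortho-formyl aryloxide (an internal redox path to an aryl ester) or by closure in the reverse sense. Cyclisation may also outrun racemisation of C2, leaving a simple kinetic resolution, and the enol may add to the ring A aldehyde in an aldol reaction.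
- Fallback with known chemistry, setting out from prenyl bromide 2 and returning at 14: commercial 2',4',6'-trihydroxyacetophenone is O-alkylated at the 4'-hydroxyl with 2 (K2CO3, acetone) to give 1-[2,6-dihydroxy-4-(3-methylbut-2-enyloxy)phenyl]ethanone F1. Both remaining hydroxyls are capped (NaH, MOMCl, DMF) to give 1-[2,6-bis(methoxymethoxy)-4-(3-methylbut-2-enyloxy)phenyl]ethanone F2. Commercial vanillin is converted with MOMCl and i-Pr2NEt into 3-methoxy-4-(methoxymethoxy)benzaldehyde F3. Claisen–Schmidt condensation of F2 and F3 (KOH, EtOH) should give (E)-1-[2,6-bis(methoxymethoxy)-4-(3-methylbut-2-enyloxy)phenyl]-3-[3-methoxy-4-(methoxymethoxy)phenyl]prop-2-en-1-one F4. Juliá–Colonna epoxidation (poly-L-leucine, urea–H2O2, DBU, THF; the D-polymer if the sense is reversed) should give [2,6-bis(methoxymethoxy)-4-(3-methylbut-2-enyloxy)phenyl]{(2R,3S)-3-[3-methoxy-4-(methoxymethoxy)phenyl]oxiran-2-yl}methanone F5. HCl in MeOH then removes the three MOM groups, and the freed 2'-hydroxyl opens the epoxide at the benzylic carbon with inversion and closes ring C to 14. C3 comes from the epoxidation and C2 from the trans-selective ring closure.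

**Step 10.**
- What may go wrong: ionisation of the allylic C–O bond or acid-catalysed addition across the trisubstituted alkene before the less labile 4'-acetal has gone, so that the prenyl group is lost or altered.
- Fallback, setting out from 13 and returning at 14: the acid treatment is pushed (HCl, MeOH, 55 °C) until both acetals and the prenyl group are gone, methanol trapping the prenyl cation. This gives (2R,3R)-3,5,7-trihydroxy-2-(4-hydroxy-3-methoxyphenyl)chroman-4-one F6. Its most acidic hydroxyl, at C7, is then alkylated with 2 (1 equiv) and K2CO3 (1 equiv) in acetone at rt to give 14; O5 is chelated and O4' is less acidic.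

**Step 8.**
- What may go wrong: oxidation of the aliphatic alcohol first, lactol formation with the benzylic hydroxyl and over-oxidation to a lactone; also enolisation, aldol reaction or air oxidation of the dialdehyde during isolation.
- Fallback, setting out from 11 and returning at 12: MnO2 in CH2Cl2 oxidises only the benzylic alcohol and should give 2-{2-hydroxy-1-[3-methoxy-4-(methoxymethoxy)phenyl]ethoxy}-6-(methoxymethoxy)-4-(3-methylbut-2-enyloxy)benzaldehyde F7. A Parikh–Doering oxidation (SO3·pyridine, DMSO, i-Pr2NEt, 0 °C) of the remaining primary alcohol then gives 12.

**Step 6.**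
- What may go wrong: slow O-alkylation of the chelated, hindered phenoxide, so that ionisation of the p-alkoxybenzylic bromide (solvolysis, C-alkylation) and aldol closure of the product enolate onto the ortho aldehyde take over.
- Fallback, setting out from 7 and returning at 10: diazo transfer (4-acetamidobenzenesulfonyl azide, DBU, MeCN) gives methyl 2-diazo-2-[3-methoxy-4-(methoxymethoxy)phenyl]acetate F8. O–H insertion of its carbene into phenol 4 (Rh2(OAc)4, 1 mol %, CH2Cl2, rt) then forms the same ether bond under neutral conditions.

**Step 1.**
- What may go wrong: C-prenylation of the phloroglucinol ring and double O-alkylation, because the phenoxide is ambident and the product is still acidic.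
- Fallback, setting out from 1 and returning at 3: a Mitsunobu etherification with 3-methylbut-2-en-1-ol (PPh3, diisopropyl azodicarboxylate, THF, 0 °C) couples the most acidic 4-hydroxyl under neutral conditions without a free phenoxide. This fallback makes no compound outside the list (F0).

## Further compounds

F1 | step 9 | 1-[2,6-dihydroxy-4-(3-methylbut-2-enyloxy)phenyl]ethanone | CC(=O)c1c(O)cc(OCC=C(C)C)cc1O
F2 | step 9 | 1-[2,6-bis(methoxymethoxy)-4-(3-methylbut-2-enyloxy)phenyl]ethanone | CC(=O)c1c(OCOC)cc(OCC=C(C)C)cc1OCOC
F3 | step 9 | 3-methoxy-4-(methoxymethoxy)benzaldehyde | COCOc1ccc(C=O)cc1OC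
F4 | step 9 | (E)-1-[2,6-bis(methoxymethoxy)-4-(3-methylbut-2-enyloxy)phenyl]-3-[3-methoxy-4-(methoxymethoxy)phenyl]prop-2-en-1-one | COCOc1ccc(/C=C/C(=O)c2c(OCOC)cc(OCC=C(C)C)cc2OCOC)cc1OC
F5 | step 9 | [2,6-bis(methoxymethoxy)-4-(3-methylbut-2-enyloxy)phenyl]{(2R,3S)-3-[3-methoxy-4-(methoxymethoxy)phenyl]oxiran-2-yl}methanone | O=C(c1c(OCOC)cc(OCC=C(C)C)cc1OCOC)[C@@H]1O[C@H]1c1ccc(OCOC)c(OC)c1
F6 | step 10 | (2R,3R)-3,5,7-trihydroxy-2-(4-hydroxy-3-methoxyphenyl)chroman-4-one | COc1cc([C@H]2Oc3cc(O)cc(O)c3C(=O)[C@@H]2O)ccc1O
F7 | step 8 | 2-{2-hydroxy-1-[3-methoxy-4-(methoxymethoxy)phenyl]ethoxy}-6-(methoxymethoxy)-4-(3-methylbut-2-enyloxy)benzaldehyde (racemic) | COCOc1ccc(C(CO)Oc2cc(OCC=C(C)C)cc(OCOC)c2C=O)cc1OC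
F8 | step 6 | methyl 2-diazo-2-[3-methoxy-4-(methoxymethoxy)phenyl]acetate | COCOc1ccc(C(=[N+]=[N-])C(=O)OC)cc1OC
F0 | step 1 | none | none
A1 | alternative 1 | (2R,3R)-3-(tert-butyldimethylsilyloxy)-2-[4-(tert-butyldimethylsilyloxy)-3-methoxyphenyl]-5,7-dihydroxychroman-4-one | COc1cc([C@H]2Oc3cc(O)cc(O)c3C(=O)[C@@H]2O[Si](C)(C)C(C)(C)C)ccc1O[Si](C)(C)C(C)(C)C
A2 | alternative 1 | methyl 4-{(2R,3R)-3-(tert-butyldimethylsilyloxy)-2-[4-(tert-butyldimethylsilyloxy)-3-methoxyphenyl]-4-oxo-3,4-dihydro-2H-pyran-6-yl}-3-oxobutanoate | COc1cc([C@H]2OC(CC(=O)CC(=O)OC)=CC(=O)[C@@H]2O[Si](C)(C)C(C)(C)C)ccc1O[Si](C)(C)C(C)(C)C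
A3 | alternative 2 | (2R,3R)-3,5,7-tris(benzyloxy)-2-[4-(benzyloxy)-3-methoxyphenyl]chroman-4-one | COc1cc([C@H]2Oc3cc(OCc4ccccc4)cc(OCc4ccccc4)c3C(=O)[C@@H]2OCc2ccccc2)ccc1OCc1ccccc1
A4 | alternative 2 | (2R,3R)-2-(benzyloxy)-3-[4-(benzyloxy)-3-methoxyphenyl]-3-[3,5-bis(benzyloxy)phenoxy]propanoic acid | COc1cc([C@@H](Oc2cc(OCc3ccccc3)cc(OCc3ccccc3)c2)[C@@H](OCc2ccccc2)C(=O)O)ccc1OCc1ccccc1
A5 | alternative 3 | (2R,3R)-3,5,7-tris(methoxymethoxy)-2-[3-methoxy-4-(methoxymethoxy)phenyl]chroman-4-one | COc1cc([C@H]2Oc3cc(OCOC)cc(OCOC)c3C(=O)[C@@H]2OCOC)ccc1OCOC
A6 | alternative 3 | 3,5-bis(methoxymethoxy)-2-(trimethylsilyl)phenyl trifluoromethanesulfonate | COCOc1cc(OCOC)c([Si](C)(C)C)c(OS(=O)(=O)C(F)(F)F)c1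
A7 | alternative 3 | methyl (2R,3R)-3-hydroxy-2-(methoxymethoxy)-3-[3-methoxy-4-(methoxymethoxy)phenyl]propanoate | COc1cc([C@@H](O)[C@@H](OCOC)C(=O)OC)ccc1OCOC
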